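**Strategy.** Everything rests on the C3–C3a bond of the 2,3-dihydrobenzofuran ring. C3 is a bare methylene flanked by the arene and the oxygen-bearing stereocentre C2, so it can start life as the methyl group of (S)-lactate. Mitsunobu inversion makes the aryl sec-alkyl ether with C2 already (R); a Pd(0)-catalysed C(sp3)–H arylation of that methyl by the ortho C–Br bond then closes the five-membered ring without touching C2. The precursor is a 2-bromo-1,3,4-trioxygenated benzene carrying O–CH(CH3)–C(CH3)2OMOM. The former resorcinol oxygen at C4 afterwards directs a Claisen allyl shift to C5 and becomes the triflate for C4 prenylation; a B-alkyl Suzuki coupling adds the reverse-prenylated resorcinol.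

Key step: step 10

Remark: the C2 descriptor encoded by the SMILES is (R). 4-Bromoresorcinol, 2-bromoresorcinol and ethyl (S)-lactate are taken as the purchased starting materials; all other inputs are catalogue reagents.

**Route**

Step 1
Reactants: 1 4-bromoresorcinol
Product: 2 1-bromo-2,4-bis(methoxymethoxy)benzene
Conditions: MOMCl (2.5 equiv), i-Pr2NEt, CH2Cl2, 0 °C → rt
Reagents that add atoms: chloromethyl methyl ether, COCCl
Why: O-alkylation of both phenols (MOM protection) should be clean with a hindered amine base and gives a group that survives the later Pd and borane steps.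

Step 2
Reactants: 2 1-bromo-2,4-bis(methoxymethoxy)benzene
Product: 3 1-bromo-5-iodo-2,4-bis(methoxymethoxy)benzene
Conditions: NIS, CF3CO2H (5 mol%), MeCN, 0 °C → rt
Reagents that add atoms: N-iodosuccinimide, O=C1CCC(=O)N1I
Why: Electrophilic aromatic iodination should go to C5, which is ortho to one alkoxy group and para to the other and, unlike C3, is not flanked by two substituents.

Step 3
Reactants: 3 1-bromo-5-iodo-2,4-bis(methoxymethoxy)benzene
Product: 4 1-bromo-2,4-bis(methoxymethoxy)-5-(2-methylbut-3-en-2-yl)benzene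
Conditions: prenylBpin (1.1 equiv), Pd(OAc)2 (3 mol%), D-t-BPF (3.6 mol%), K3PO4 (aq), THF, 40 °C
Reagents that add atoms: 3-methylbut-2-enylboronic acid pinacol ester, CC(C)=CCB1OC(C)(C)C(C)(C)O1
Why: Allyl–aryl Suzuki–Miyaura coupling under γ-selective conditions: C–I adds to Pd before C–Br, SE2′ transmetalation places Pd on the tertiary allyl carbon, and the bulky wide-bite-angle bisphosphine should force reductive elimination before σ–π–σ isomerisation, giving the 1,1-dimethylallyl arene.

Step 4
Reactants: 5 2-bromoresorcinol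
Product: 7 3-bromo-2,4-dihydroxybenzaldehyde, via iminium chloride 6 (not isolated)
Conditions: POCl3, DMF, MeCN, 0 °C → rt; then H2O, 50 °C
Reagents that add atoms: N,N-dimethylformamide, CN(C)C=O; water, O
Why: Vilsmeier–Haack formylation can only attack the equivalent C4/C6 positions of the symmetric resorcinol (ortho to one OH, para to the other), so a single aldehyde should result after hydrolysis of the iminium salt.

Step 5
Reactants: 7 3-bromo-2,4-dihydroxybenzaldehyde
Product: 8 3-bromo-2-hydroxy-4-[(triisopropylsilyl)oxy]benzaldehyde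
Conditions: TIPSCl (1.05 equiv), imidazole, CH2Cl2, 0 °C
Reagents that add atoms: chlorotriisopropylsilane, CC(C)[Si](Cl)(C(C)C)C(C)C
Why: Silylation should be selective for the 4-OH because the 2-OH is locked in a hydrogen bond to the aldehyde; TIPS is chosen because it offers no aryl or primary C–H bond that could compete in step 10.

Step 6
Reactants: 8 3-bromo-2-hydroxy-4-[(triisopropylsilyl)oxy]benzaldehyde; 9 ethyl (S)-lactate
Product: 10 ethyl (R)-2-{2-bromo-6-formyl-3-[(triisopropylsilyl)oxy]phenoxy}propanoate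
Conditions: PPh3, DIAD, THF, 0 °C → rt
Reagents that add atoms: none
Why: Mitsunobu etherification of the acidic salicylaldehyde OH is an SN2 displacement at the lactate carbinol carbon, so (S)-lactate should give the (R)-aryloxypropanoate with inversion; this sets the only stereocentre of the target.

Step 7
Reactants: 10 ethyl (R)-2-{2-bromo-6-formyl-3-[(triisopropylsilyl)oxy]phenoxy}propanoate
Product: 11 ethyl (R)-2-{2-bromo-6-(formyloxy)-3-[(triisopropylsilyl)oxy]phenoxy}propanoate
Conditions: mCPBA, CH2Cl2, 0 °C → rt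
Reagents that add atoms: 3-chloroperbenzoic acid, OOC(=O)c1cccc(Cl)c1
Why: Baeyer–Villiger (Dakin-type) oxidation: the electron-rich aryl group, with ortho-alkoxy and para-silyloxy donors, should migrate in preference to hydrogen and give the aryl formate.

Step 8
Reactants: 11 ethyl (R)-2-{2-bromo-6-(formyloxy)-3-[(triisopropylsilyl)oxy]phenoxy}propanoate
Product: 13 3-bromo-2-{[(R)-3-hydroxy-3-methylbutan-2-yl]oxy}-4-[(triisopropylsilyl)oxy]phenol, via methyl ketone 12 (not isolated)
Conditions: MeMgBr (5 equiv), THF, 0 °C → rt; aq. NH4Cl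
Reagents that add atoms: methylmagnesium bromide, C[Mg]Br
Why: Excess Grignard reagent should cleave the formate to the phenoxide and add twice to the ester to give the tertiary carbinol; addition to the intermediate ketone is faster than its enolisation, so C2 should not epimerise.

Step 9
Reactants: 13 3-bromo-2-{[(R)-3-hydroxy-3-methylbutan-2-yl]oxy}-4-[(triisopropylsilyl)oxy]phenol
Product: 14 {2-bromo-4-(methoxymethoxy)-3-{[(R)-3-(methoxymethoxy)-3-methylbutan-2-yl]oxy}phenoxy}triisopropylsilane
Conditions: MOMCl (4 equiv), i-Pr2NEt, Bu4NI (cat.), ClCH2CH2Cl, 60 °C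
Reagents that add atoms: chloromethyl methyl ether, COCCl
Why: Alkylation with MOMCl should protect the phenol and, with iodide catalysis and warming, the hindered tertiary alcohol in the same operation, so that no free OH can bind palladium in step 10.

Step 10
Reactants: 14 {2-bromo-4-(methoxymethoxy)-3-{[(R)-3-(methoxymethoxy)-3-methylbutan-2-yl]oxy}phenoxy}triisopropylsilane
Product: 15 {[(R)-7-(methoxymethoxy)-2-[2-(methoxymethoxy)propan-2-yl]-2,3-dihydrobenzofuran-4-yl]oxy}triisopropylsilane
Conditions: Pd(OAc)2 (10 mol%), PCy3·HBF4 (20 mol%), PivOH (30 mol%), Cs2CO3 (1.5 equiv), mesitylene, 140 °C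
Reagents that add atoms: none
Why: Oxidative addition of Pd(0)/PCy3 into the C–Br bond gives an arylpalladium pivalate, which cleaves a C–H bond of the adjacent O–CH(CH3) methyl by concerted metalation–deprotonation through a six-membered oxapalladacycle; C(sp2)–C(sp3) reductive elimination then forms the C3–C3a bond. The closest known reaction type is the Pd(0)-catalysed intramolecular C(sp3)–H arylation of 2-halophenyl alkyl ethers to 2,3-dihydrobenzofurans (and of N-alkyl-2-haloanilines to indolines). The dihydrofuran ring closes in the reductive elimination, the five-membered ring emerging from the six-membered palladacycle. No stereocentre is created: C2 comes from (S)-lactate with Mitsunobu inversion and its own C–H bond is not the one cleaved, so (R) should be carried through. The step needs site selectivity among C–H bonds, and only this methyl offers a primary C–H through a six-membered palladacycle: the gem-dimethyl, MOM and isopropyl methyls would need seven-membered palladacycles, the TIPS methine is tertiary, and no aryl C–H or alkene is within reach, which is why the neighbouring oxygen is silylated rather than benzylated or allylated at this stage.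

Step 11
Reactants: 15 {[(R)-7-(methoxymethoxy)-2-[2-(methoxymethoxy)propan-2-yl]-2,3-dihydrobenzofuran-4-yl]oxy}triisopropylsilane
Product: 17 (R)-4-(allyloxy)-7-(methoxymethoxy)-2-[2-(methoxymethoxy)propan-2-yl]-2,3-dihydrobenzofuran, via phenol 16 (not isolated)
Conditions: TBAF (1.1 equiv), THF, 0 °C; then allyl bromide, rt
Reagents that add atoms: allyl bromide, C=CCBr
Why: Fluoride should cleave the aryl silyl ether, and the resulting tetrabutylammonium phenoxide is O-allylated in the same flask (Williamson ether synthesis).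

Step 12
Reactants: 17 (R)-4-(allyloxy)-7-(methoxymethoxy)-2-[2-(methoxymethoxy)propan-2-yl]-2,3-dihydrobenzofuran
Product: 19 (R)-5-allyl-7-(methoxymethoxy)-2-[2-(methoxymethoxy)propan-2-yl]-2,3-dihydrobenzofuran-4-ol, via cyclohexadienone 18 (not isolated)
Conditions: PhNEt2, 190 °C (sealed tube)
Reagents that add atoms: none
Why: Aromatic Claisen rearrangement: of the two ortho positions only C5 carries hydrogen (C3a is the ring-fusion carbon), so the [3,3] shift and tautomerisation should place the allyl group at C5 and return the C4 phenol.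

Step 13
Reactants: 19 (R)-5-allyl-7-(methoxymethoxy)-2-[2-(methoxymethoxy)propan-2-yl]-2,3-dihydrobenzofuran-4-ol
Product: 20 (R)-5-allyl-7-(methoxymethoxy)-2-[2-(methoxymethoxy)propan-2-yl]-2,3-dihydrobenzofuran-4-yl trifluoromethanesulfonate
Conditions: Tf2O, pyridine, CH2Cl2, −20 → 0 °C
Reagents that add atoms: trifluoromethanesulfonic anhydride, O=S(=O)(OS(=O)(=O)C(F)(F)F)C(F)(F)F
Why: O-Sulfonylation of the hindered phenol turns the C4 oxygen into a cross-coupling leaving group, while pyridine keeps the MOM acetals from being activated.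

Step 14
Reactants: 20 (R)-5-allyl-7-(methoxymethoxy)-2-[2-(methoxymethoxy)propan-2-yl]-2,3-dihydrobenzofuran-4-yl trifluoromethanesulfonate
Product: 21 (R)-5-allyl-7-(methoxymethoxy)-2-[2-(methoxymethoxy)propan-2-yl]-4-(3-methylbut-2-en-1-yl)-2,3-dihydrobenzofuran
Conditions: prenylSnBu3, Pd(PPh3)4 (10 mol%), LiCl, DMF, 100 °C
Reagents that add atoms: tributyl(3-methylbut-2-en-1-yl)stannane, CCCC[Sn](CCCC)(CCCC)CC=C(C)C
Why: LiCl-assisted Stille coupling of the aryl triflate with the allylstannane; reductive elimination at the unsubstituted allyl terminus should be favoured at the di-ortho-substituted aryl group and give the linear prenyl group.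

Step 15
Reactants: 21 (R)-5-allyl-7-(methoxymethoxy)-2-[2-(methoxymethoxy)propan-2-yl]-4-(3-methylbut-2-en-1-yl)-2,3-dihydrobenzofuran; 4 1-bromo-2,4-bis(methoxymethoxy)-5-(2-methylbut-3-en-2-yl)benzene
Product: 23 (R)-5-{3-[2,4-bis(methoxymethoxy)-5-(2-methylbut-3-en-2-yl)phenyl]propyl}-7-(methoxymethoxy)-2-[2-(methoxymethoxy)propan-2-yl]-4-(3-methylbut-2-en-1-yl)-2,3-dihydrobenzofuran, via B-alkyl-9-BBN 22 (not isolated)
Conditions: 9-BBN (1.05 equiv), THF, 0 °C → rt; then K3PO4 (3 M aq), 4, PdCl2(dppf) (5 mol%), DMF, 60 °C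
Reagents that add atoms: none
Why: 9-BBN should hydroborate the terminal allyl group anti-Markovnikov far faster than the trisubstituted prenyl alkene, and the B-alkyl Suzuki–Miyaura coupling with the aryl bromide then forms the sp3–sp2 bond of the propane bridge (aqueous base is added before 4 so that no B–H remains to attack its vinyl group).

Step 16
Reactants: 23 (R)-5-{3-[2,4-bis(methoxymethoxy)-5-(2-methylbut-3-en-2-yl)phenyl]propyl}-7-(methoxymethoxy)-2-[2-(methoxymethoxy)propan-2-yl]-4-(3-methylbut-2-en-1-yl)-2,3-dihydrobenzofuran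
Product: 24 4-{3-[(R)-7-hydroxy-2-(2-hydroxypropan-2-yl)-4-(3-methylbut-2-en-1-yl)-2,3-dihydrobenzofuran-5-yl]propyl}-6-(2-methylbut-3-en-2-yl)benzene-1,3-diol (CNP0189999.1)
Conditions: HCl (1.25 M in MeOH), THF, 40 °C
Reagents that add atoms: none
Why: Acid-catalysed acetal exchange with methanol should remove the three aryl MOM ethers and the tertiary alkyl MOM ether under conditions mild enough not to protonate the prenyl and 1,1-dimethylallyl alkenes.

**Compound list**

1 | 4-bromobenzene-1,3-diol (4-bromoresorcinol) | Oc1ccc(Br)c(O)c1 | starting material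
2 | 1-bromo-2,4-bis(methoxymethoxy)benzene | COCOc1ccc(Br)c(OCOC)c1 | intermediate
3 | 1-bromo-5-iodo-2,4-bis(methoxymethoxy)benzene | COCOc1cc(OCOC)c(Br)cc1I | intermediate
4 | 1-bromo-2,4-bis(methoxymethoxy)-5-(2-methylbut-3-en-2-yl)benzene | C=CC(C)(C)c1cc(Br)c(OCOC)cc1OCOC | intermediate
5 | 2-bromobenzene-1,3-diol (2-bromoresorcinol) | Oc1cccc(O)c1Br | starting material
6 | N-[(3-bromo-2,4-dihydroxyphenyl)methylidene]-N-methylmethanaminium chloride | C[N+](C)=Cc1ccc(O)c(Br)c1O.[Cl-] | intermediate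
7 | 3-bromo-2,4-dihydroxybenzaldehyde | O=Cc1ccc(O)c(Br)c1O | intermediate
8 | 3-bromo-2-hydroxy-4-[(triisopropylsilyl)oxy]benzaldehyde | O=Cc1ccc(O[Si](C(C)C)(C(C)C)C(C)C)c(Br)c1O | intermediate
9 | ethyl (S)-2-hydroxypropanoate (ethyl (S)-lactate) | C[C@H](O)C(=O)OCC | starting material
10 | ethyl (R)-2-{2-bromo-6-formyl-3-[(triisopropylsilyl)oxy]phenoxy}propanoate | C[C@@H](Oc1c(C=O)ccc(O[Si](C(C)C)(C(C)C)C(C)C)c1Br)C(=O)OCC | intermediate
11 | ethyl (R)-2-{2-bromo-6-(formyloxy)-3-[(triisopropylsilyl)oxy]phenoxy}propanoate | C[C@@H](Oc1c(OC=O)ccc(O[Si](C(C)C)(C(C)C)C(C)C)c1Br)C(=O)OCC | intermediate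
12 | (R)-3-{2-bromo-6-hydroxy-3-[(triisopropylsilyl)oxy]phenoxy}butan-2-one | C[C@@H](Oc1c(O)ccc(O[Si](C(C)C)(C(C)C)C(C)C)c1Br)C(C)=O | intermediate
13 | 3-bromo-2-{[(R)-3-hydroxy-3-methylbutan-2-yl]oxy}-4-[(triisopropylsilyl)oxy]phenol | C[C@@H](Oc1c(O)ccc(O[Si](C(C)C)(C(C)C)C(C)C)c1Br)C(C)(C)O | intermediate
14 | {2-bromo-4-(methoxymethoxy)-3-{[(R)-3-(methoxymethoxy)-3-methylbutan-2-yl]oxy}phenoxy}triisopropylsilane | C[C@@H](Oc1c(OCOC)ccc(O[Si](C(C)C)(C(C)C)C(C)C)c1Br)C(C)(C)OCOC | intermediate
15 | {[(R)-7-(methoxymethoxy)-2-[2-(methoxymethoxy)propan-2-yl]-2,3-dihydrobenzofuran-4-yl]oxy}triisopropylsilane | COCOC(C)(C)[C@H]1Cc2c(O[Si](C(C)C)(C(C)C)C(C)C)ccc(OCOC)c2O1 | intermediate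
16 | (R)-7-(methoxymethoxy)-2-[2-(methoxymethoxy)propan-2-yl]-2,3-dihydrobenzofuran-4-ol | COCOC(C)(C)[C@H]1Cc2c(O)ccc(OCOC)c2O1 | intermediate
17 | (R)-4-(allyloxy)-7-(methoxymethoxy)-2-[2-(methoxymethoxy)propan-2-yl]-2,3-dihydrobenzofuran | COCOC(C)(C)[C@H]1Cc2c(OCC=C)ccc(OCOC)c2O1 | intermediate
18 | (2R)-5-allyl-7-(methoxymethoxy)-2-[2-(methoxymethoxy)propan-2-yl]-3,5-dihydrobenzofuran-4(2H)-one (C5 epimers) | COCOC(C)(C)[C@H]1CC2=C(O1)C(OCOC)=CC(CC=C)C2=O | intermediate
19 | (R)-5-allyl-7-(methoxymethoxy)-2-[2-(methoxymethoxy)propan-2-yl]-2,3-dihydrobenzofuran-4-ol | COCOC(C)(C)[C@H]1Cc2c(O)c(CC=C)cc(OCOC)c2O1 | intermediate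
20 | (R)-5-allyl-7-(methoxymethoxy)-2-[2-(methoxymethoxy)propan-2-yl]-2,3-dihydrobenzofuran-4-yl trifluoromethanesulfonate | COCOC(C)(C)[C@H]1Cc2c(OS(=O)(=O)C(F)(F)F)c(CC=C)cc(OCOC)c2O1 | intermediate
21 | (R)-5-allyl-7-(methoxymethoxy)-2-[2-(methoxymethoxy)propan-2-yl]-4-(3-methylbut-2-en-1-yl)-2,3-dihydrobenzofuran | COCOC(C)(C)[C@H]1Cc2c(CC=C(C)C)c(CC=C)cc(OCOC)c2O1 | intermediate
22 | 9-{3-[(R)-7-(methoxymethoxy)-2-[2-(methoxymethoxy)propan-2-yl]-4-(3-methylbut-2-en-1-yl)-2,3-dihydrobenzofuran-5-yl]propyl}-9-borabicyclo[3.3.1]nonane | COCOC(C)(C)[C@H]1Cc2c(CC=C(C)C)c(CCCB3C4CCCC3CCC4)cc(OCOC)c2O1 | intermediate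
23 | (R)-5-{3-[2,4-bis(methoxymethoxy)-5-(2-methylbut-3-en-2-yl)phenyl]propyl}-7-(methoxymethoxy)-2-[2-(methoxymethoxy)propan-2-yl]-4-(3-methylbut-2-en-1-yl)-2,3-dihydrobenzofuran | COCOC(C)(C)[C@H]1Cc2c(CC=C(C)C)c(CCCc3cc(C(C)(C)C=C)c(OCOC)cc3OCOC)cc(OCOC)c2O1 | intermediate
24 | 4-{3-[(R)-7-hydroxy-2-(2-hydroxypropan-2-yl)-4-(3-methylbut-2-en-1-yl)-2,3-dihydrobenzofuran-5-yl]propyl}-6-(2-methylbut-3-en-2-yl)benzene-1,3-diol | C=CC(C)(C)c1cc(CCCc2cc(O)c3c(c2CC=C(C)C)C[C@H](C(C)(C)O)O3)c(O)cc1O | target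

**Totals.** Total step count: 16. Longest linear sequence: 13 steps (steps 4–16, from 2-bromoresorcinol); steps 1–3 make the second fragment.

**Steps most likely to fail**

1. Step 10 (ring closure). Oxidative addition at the C–Br bond flanked by two oxygen substituents may be slow. After C–H palladation, β-hydride elimination from C2 could compete with reductive elimination, giving enol ether and reduced arene and, through reinsertion, eroding the configuration at C2. Fallback: form the same C3–C3a bond by a Parham-type anionic cyclisation (aryllithium onto a bromomethyl group). It sets out from 8. Commercial methyl (S)-2,2-dimethyl-1,3-dioxolane-4-carboxylate would be methanolysed (TsOH, MeOH) to methyl (S)-2,3-dihydroxypropanoate F1 and silylated at the primary hydroxyl (TBDPSCl, imidazole) to methyl (S)-3-[(tert-butyldiphenylsilyl)oxy]-2-hydroxypropanoate F2. Mitsunobu reaction of 8 with F2 should give, with inversion, methyl (R)-2-{2-bromo-6-formyl-3-[(triisopropylsilyl)oxy]phenoxy}-3-[(tert-butyldiphenylsilyl)oxy]propanoate F3. mCPBA would give the aryl formate F4, and MeMgBr the phenol carbinol F5. MOMCl/i-Pr2NEt would give the bis-MOM ether F6, and TBAF would remove both silyl groups to give the phenol primary alcohol F7. CBr4/PPh3 would convert only the primary alcohol into the bromide F8. n-BuLi (2.1 equiv, THF, −100 °C → rt) would then deprotonate the phenol, exchange the aryl bromide and cyclise 5-exo-tet onto CH2Br. The fallback comes back to the route at 16, here isolated, which is allylated (allyl bromide, K2CO3) to 17.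

2. Step 14 (prenylation of the triflate). Allyl transposition in the π-allyl intermediate could deliver the 1,1-dimethylallyl isomer, and slow oxidative addition at the di-ortho-substituted, electron-rich triflate could allow triflate hydrolysis or isomerisation of the neighbouring allyl group. Fallback: build the prenyl group by allylation and cross-metathesis after the fragment union. It sets out from 19. Hydroboration (9-BBN, 2.1 equiv) and B-alkyl Suzuki coupling with 4 would give (R)-5-{3-[2,4-bis(methoxymethoxy)-5-(2-methylbut-3-en-2-yl)phenyl]propyl}-7-(methoxymethoxy)-2-[2-(methoxymethoxy)propan-2-yl]-2,3-dihydrobenzofuran-4-ol F9. Tf2O/pyridine would give its triflate F10. Stille coupling with allyltributylstannane, which has no regiochemical ambiguity, would give the 4-allyl compound F11. Cross-metathesis with 2-methyl-2-butene (second-generation Ru–NHC catalyst) should convert only the unhindered allyl group, because the 1,1-dimethylallyl vinyl group has a quaternary allylic carbon. The fallback comes back at 23.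

3. Step 3 (γ-selective coupling). σ–π–σ isomerisation before reductive elimination would give the linear prenyl isomer, and over-reaction at the C–Br bond would consume the handle for step 15. Fallback: O-prenylation and aromatic Claisen rearrangement. It sets out from 1. Prenyl bromide (1 equiv) with K2CO3 in acetone should alkylate mainly the less hindered hydroxyl para to bromine, giving 2-bromo-5-[(3-methylbut-2-en-1-yl)oxy]phenol F12. Heating (PhNEt2, 180 °C) should shift the prenyl group with allylic inversion to the free ortho position para to the other hydroxyl, giving 4-bromo-6-(2-methylbut-3-en-2-yl)benzene-1,3-diol F13. MOMCl/i-Pr2NEt then gives 4, where the fallback comes back to the route.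

Further compounds
F1 | step 10 | methyl (S)-2,3-dihydroxypropanoate | OC[C@H](O)C(=O)OC
F2 | step 10 | methyl (S)-3-[(tert-butyldiphenylsilyl)oxy]-2-hydroxypropanoate | CC(C)(C)[Si](OC[C@H](O)C(=O)OC)(c1ccccc1)c1ccccc1
F3 | step 10 | methyl (R)-2-{2-bromo-6-formyl-3-[(triisopropylsilyl)oxy]phenoxy}-3-[(tert-butyldiphenylsilyl)oxy]propanoate | CC(C)(C)[Si](OC[C@@H](Oc1c(C=O)ccc(O[Si](C(C)C)(C(C)C)C(C)C)c1Br)C(=O)OC)(c1ccccc1)c1ccccc1
F4 | step 10 | methyl (R)-2-{2-bromo-6-(formyloxy)-3-[(triisopropylsilyl)oxy]phenoxy}-3-[(tert-butyldiphenylsilyl)oxy]propanoate | CC(C)(C)[Si](OC[C@@H](Oc1c(OC=O)ccc(O[Si](C(C)C)(C(C)C)C(C)C)c1Br)C(=O)OC)(c1ccccc1)c1ccccc1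
F5 | step 10 | 3-bromo-2-{[(R)-1-[(tert-butyldiphenylsilyl)oxy]-3-hydroxy-3-methylbutan-2-yl]oxy}-4-[(triisopropylsilyl)oxy]phenol | CC(C)(C)[Si](OC[C@@H](Oc1c(O)ccc(O[Si](C(C)C)(C(C)C)C(C)C)c1Br)C(C)(C)O)(c1ccccc1)c1ccccc1
F6 | step 10 | {2-bromo-3-{[(R)-1-[(tert-butyldiphenylsilyl)oxy]-3-(methoxymethoxy)-3-methylbutan-2-yl]oxy}-4-(methoxymethoxy)phenoxy}triisopropylsilane | CC(C)(C)[Si](OC[C@@H](Oc1c(OCOC)ccc(O[Si](C(C)C)(C(C)C)C(C)C)c1Br)C(C)(C)OCOC)(c1ccccc1)c1ccccc1
F7 | step 10 | 2-bromo-3-{[(R)-1-hydroxy-3-(methoxymethoxy)-3-methylbutan-2-yl]oxy}-4-(methoxymethoxy)phenol | OC[C@@H](Oc1c(OCOC)ccc(O)c1Br)C(C)(C)OCOC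
F8 | step 10 | 2-bromo-3-{[(S)-1-bromo-3-(methoxymethoxy)-3-methylbutan-2-yl]oxy}-4-(methoxymethoxy)phenol | BrC[C@@H](Oc1c(OCOC)ccc(O)c1Br)C(C)(C)OCOC
F9 | step 14 | (R)-5-{3-[2,4-bis(methoxymethoxy)-5-(2-methylbut-3-en-2-yl)phenyl]propyl}-7-(methoxymethoxy)-2-[2-(methoxymethoxy)propan-2-yl]-2,3-dihydrobenzofuran-4-ol | COCOC(C)(C)[C@H]1Cc2c(O)c(CCCc3cc(C(C)(C)C=C)c(OCOC)cc3OCOC)cc(OCOC)c2O1
F10 | step 14 | (R)-5-{3-[2,4-bis(methoxymethoxy)-5-(2-methylbut-3-en-2-yl)phenyl]propyl}-7-(methoxymethoxy)-2-[2-(methoxymethoxy)propan-2-yl]-2,3-dihydrobenzofuran-4-yl trifluoromethanesulfonate | COCOC(C)(C)[C@H]1Cc2c(OS(=O)(=O)C(F)(F)F)c(CCCc3cc(C(C)(C)C=C)c(OCOC)cc3OCOC)cc(OCOC)c2O1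
F11 | step 14 | (R)-4-allyl-5-{3-[2,4-bis(methoxymethoxy)-5-(2-methylbut-3-en-2-yl)phenyl]propyl}-7-(methoxymethoxy)-2-[2-(methoxymethoxy)propan-2-yl]-2,3-dihydrobenzofuran | COCOC(C)(C)[C@H]1Cc2c(CC=C)c(CCCc3cc(C(C)(C)C=C)c(OCOC)cc3OCOC)cc(OCOC)c2O1
F12 | step 3 | 2-bromo-5-[(3-methylbut-2-en-1-yl)oxy]phenol | CC(C)=CCOc1ccc(Br)c(O)c1
F13 | step 3 | 4-bromo-6-(2-methylbut-3-en-2-yl)benzene-1,3-diol | C=CC(C)(C)c1cc(Br)c(O)cc1O
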